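## Retrosynthetic overview

1. The target has a 2,6-cis-diequatorial oxane with an axial 4-OH. It comes from its all-equatorial C4 epimer by SN2 inversion of the one carbinol that takes no part in ring formation.
2. The oxane is the only ring. It is closed at the benzylic carbon, where the 5-OH of a linear diarylheptanoid adds 1,6 to a p-quinone methide.
3. The quinone methide is made by direct dehydrogenation of unprotected (3S,5S)-octahydrocurcumin. This diol has a twofold axis, so both ArCH2 groups and both OH groups are homotopic and either end gives the same enantiomer. The syn-diol that maps directly onto the target is meso and could only give racemate.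
4. The diol comes from tetrahydrocurcumin by double asymmetric hydrogenation of the β-diketone.

**Assumption:** tetrahydrocurcumin (hydrogenated curcumin, sold in bulk as a cosmetic ingredient) is taken as a cheap commercial starting material.

**Stereochemical bookkeeping:** heptane C1/C3/C5 correspond to oxane C2/C4/C6. The target is (2S,4S,6S), with the aryl and arylethyl groups cis and the 4-OH trans to both. C6 is set in step 1. C2 is set in step 2. C4 is set in step 1 and inverted in step 3.

## Route

**Step 1**
Reactants: 1 tetrahydrocurcumin, 1,7-bis(4-hydroxy-3-methoxyphenyl)heptane-3,5-dione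
Product: 2 (3S,5S)-1,7-bis(4-hydroxy-3-methoxyphenyl)heptane-3,5-diol (anti, twofold-symmetric octahydrocurcumin)
Conditions: H2 (70 atm), RuCl2[(S)-BINAP] (0.5 mol %), MeOH, 50 °C; the minor meso diol is removed by crystallisation or chromatography
Reagents that add atoms: none
Why: This is a Noyori asymmetric hydrogenation of a β-diketone, in which the 1,3-dioxygen unit chelates divalent ruthenium and (S)-BINAP gives first the (S)-β-hydroxy ketone and then, catalyst-matched and hydroxyl-assisted, the anti (3S,5S)-diol, while the minor first-step enantiomer drains into the separable meso diol so that 2 is essentially enantiopure and the phenols and arenes stay inert.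

**Step 2**
Reactants: 2 (3S,5S)-octahydrocurcumin
Product: 4 (2S,4R,6S)-2-(4-hydroxy-3-methoxyphenyl)-6-[2-(4-hydroxy-3-methoxyphenyl)ethyl]oxan-4-ol (all-cis, all-equatorial), via p-quinone methide 3 (not isolated)
Conditions: DDQ (0.9 equiv, slow addition), 4 Å MS, MeCN/CH2Cl2 (0.01 M), −20 → 0 °C; unreacted 2 is recovered and recycled
Reagents that add atoms: none
Why: This is a biomimetic phenol-to-p-quinone-methide dehydrogenation followed by intramolecular oxa-1,6-conjugate addition, in which the 5-OH closes a 6-exo chair with the side chain, the 3-OH and the arylidene all equatorial, and because the closure stays reversible under the acidic hydroquinone the 2,6-cis isomer (new C2 = S) is both the kinetic and the thermodynamic product, the twofold axis of 2 makes oxidation at either end give the identical enantiomer, and attack by the 3-OH would need an oxetane.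

**Step 3**
Reactants: 4 all-equatorial oxan-4-ol
Product: 6 (2S,4S,6S)-2-(4-hydroxy-3-methoxyphenyl)-6-[2-(4-hydroxy-3-methoxyphenyl)ethyl]oxan-4-ol (target), via axial 4-nitrobenzoate 5 (not isolated)
Conditions: 4-O2NC6H4CO2H, PPh3, DIAD, THF, 0 °C → rt; then MeOH, K2CO3 (catalyst of the transesterification), rt, same flask, under Ar; aq NH4Cl work-up
Reagents that add atoms: 4-nitrobenzoic acid, O=C(O)c1ccc(cc1)[N+](=O)[O-] (its carboxyl oxygen becomes the C4 oxygen of 6)
Why: This is a Mitsunobu inversion followed by transesterification, in which only the aliphatic OH becomes an alkoxyphosphonium leaving group and the much more acidic carboxylic acid (pKa 3.4 against about 10 for the guaiacols) is the nucleophile, so SN2 displacement turns the equatorial (4R) into the axial (4S) C–O bond, and K2CO3/MeOH then cleaves the acyl–oxygen bond (and any adventitious aryl ester) without touching C2, C4 or C6.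

## Compound list

| No. | Name | SMILES | Role |
|---|---|---|---|
| 1 | tetrahydrocurcumin | COc1cc(CCC(=O)CC(=O)CCc2ccc(O)c(OC)c2)ccc1O | starting material |
| 2 | (3S,5S)-1,7-bis(4-hydroxy-3-methoxyphenyl)heptane-3,5-diol | COc1cc(CC[C@H](O)C[C@@H](O)CCc2ccc(O)c(OC)c2)ccc1O | intermediate |
| 3 | 4-[(3S,5S)-3,5-dihydroxy-7-(4-hydroxy-3-methoxyphenyl)heptylidene]-2-methoxycyclohexa-2,5-dien-1-one | COc1cc(CC[C@H](O)C[C@@H](O)CC=C2C=CC(=O)C(OC)=C2)ccc1O | intermediate (not isolated) |
| 4 | (2S,4R,6S)-2-(4-hydroxy-3-methoxyphenyl)-6-[2-(4-hydroxy-3-methoxyphenyl)ethyl]oxan-4-ol | COc1cc(CC[C@H]2C[C@@H](O)C[C@@H](c3ccc(O)c(OC)c3)O2)ccc1O | intermediate |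
| 5 | (2S,4S,6S)-2-(4-hydroxy-3-methoxyphenyl)-6-[2-(4-hydroxy-3-methoxyphenyl)ethyl]oxan-4-yl 4-nitrobenzoate | COc1cc(CC[C@H]2C[C@H](OC(=O)c3ccc(cc3)[N+](=O)[O-])C[C@@H](c3ccc(O)c(OC)c3)O2)ccc1O | intermediate (not isolated) |
| 6 | (2S,4S,6S)-2-(4-hydroxy-3-methoxyphenyl)-6-[2-(4-hydroxy-3-methoxyphenyl)ethyl]oxan-4-ol | COc1cc(CC[C@H]2C[C@H](O)C[C@@H](c3ccc(O)c(OC)c3)O2)ccc1O | target |

## Step count and risks

Total step count: 3. Longest linear sequence: 3.

**Steps most likely to fail, riskiest first**

**Step 2.**
- Risk: Product 4 still carries one guaiacyl-CH2 that is as oxidisable as the two in 2. A single pass is therefore statistically capped near 50 %. The quinone methide can also tautomerise to the styrene or be trapped intermolecularly. The C2–H of 4 is protected only by poor alignment with the aryl π system.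
- Fallback (sets out from 2, comes back at 6): The two homotopic phenols are told apart before the oxidation. One equivalent of Ac2O under Schotten–Baumann conditions (aq NaOH/CH2Cl2, 0 °C) gives the mono(aryl acetate) F1. The bis-acetate and unreacted 2 are recycled. The acetoxyarene is too electron-poor for DDQ, so a slight excess of DDQ can now take the reaction to full conversion through the p-quinone methide acetate F2 to the all-equatorial oxanol acetate F3. F3 then goes through the conditions of step 3. The axial 4-nitrobenzoate acetate F4 loses both esters in the K2CO3/MeOH stage and gives 6.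

**Step 3.**
- Risk: The phenols may be O-alkylated, or the activated alcohol may eliminate to a dihydropyran during the axial-forming displacement.
- Fallback (sets out from 4, comes back at 6): The SN2 inversion is replaced by an oxidation/reduction pair. Swern oxidation ((COCl)2, DMSO, Et3N, CH2Cl2, −78 °C) gives the cis-oxan-4-one F5. LiBH(s-Bu)3 (4 equiv, two of them consumed by the phenols) in THF at −78 °C then attacks from the equatorial face and gives the axial alcohol 6.

**Step 1.**
- Risk: The reaction may stall at the hydroxy ketone or give a poor anti:syn ratio in the second reduction.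
- Fallback (sets out from 1, comes back at 2): The two carbinols are set one at a time, the second under substrate control. An (S)-selective ketoreductase (NADPH, glucose/glucose dehydrogenase recycling, pH 7 buffer) reduces one carbonyl to (S)-hexahydrocurcumin F6. Hydroxyl-directed Evans–Saksena reduction with Me4NBH(OAc)3 in MeCN/AcOH at −30 °C then gives the anti diol 2.

## Further compounds

F1 | step 2 | 4-[(3S,5S)-3,5-dihydroxy-7-(4-hydroxy-3-methoxyphenyl)heptyl]-2-methoxyphenyl acetate | COc1cc(CC[C@H](O)C[C@@H](O)CCc2ccc(O)c(OC)c2)ccc1OC(C)=O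
F2 | step 2 | 4-[(3S,5S)-3,5-dihydroxy-7-(3-methoxy-4-oxocyclohexa-2,5-dien-1-ylidene)heptyl]-2-methoxyphenyl acetate | COc1cc(CC[C@H](O)C[C@@H](O)CC=C2C=CC(=O)C(OC)=C2)ccc1OC(C)=O
F3 | step 2 | 4-{2-[(2S,4R,6S)-4-hydroxy-6-(4-hydroxy-3-methoxyphenyl)oxan-2-yl]ethyl}-2-methoxyphenyl acetate | COc1cc(CC[C@H]2C[C@@H](O)C[C@@H](c3ccc(O)c(OC)c3)O2)ccc1OC(C)=O
F4 | step 2 | (2S,4S,6S)-2-[2-(4-acetoxy-3-methoxyphenyl)ethyl]-6-(4-hydroxy-3-methoxyphenyl)oxan-4-yl 4-nitrobenzoate | COc1cc(CC[C@H]2C[C@H](OC(=O)c3ccc(cc3)[N+](=O)[O-])C[C@@H](c3ccc(O)c(OC)c3)O2)ccc1OC(C)=O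
F5 | step 3 | (2S,6S)-2-(4-hydroxy-3-methoxyphenyl)-6-[2-(4-hydroxy-3-methoxyphenyl)ethyl]oxan-4-one | COc1cc(CC[C@H]2CC(=O)C[C@@H](c3ccc(O)c(OC)c3)O2)ccc1O
F6 | step 1 | (5S)-5-hydroxy-1,7-bis(4-hydroxy-3-methoxyphenyl)heptan-3-one | COc1cc(CC[C@H](O)CC(=O)CCc2ccc(O)c(OC)c2)ccc1O
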